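## Structural features

The target is a 3-hydroxyisoflavanone. Ring A (a benzene ring with a free phenol at C7) is fused to the heterocyclic ring C (O1, C2, C3, C4), and C3 carries both a hydroxyl group and ring B. Ring B is pentasubstituted: C1' is bonded to C3, C2' and C3' bear free hydroxyls (a catechol), C4' a methoxy group and C5' a 1,1-dimethylallyl (reverse prenyl) group, so only C6' carries hydrogen. C3 is the only stereocentre and is R. It is bonded to O, C1', the C4 carbonyl carbon and the C2 methylene, has no stereogenic neighbour and no hydrogen, so it cannot epimerise by enolisation; it is lost only if the C3–O bond ionises or the C2–C3 bond breaks. The fragile groups are the catechol (oxidised by air in base and by quinone oxidants), the tertiary benzylic α-ketol (ionisation at C3 is assisted by O2' and O4', so acid leads towards the isoflavone, and base invites an α-ketol shift) and the terminal vinyl group (no hydrogenolysis, limited tolerance of strong acid and electrophilic halogen). The real difficulty is C3: a crowded, fully substituted, oxygenated carbon between an ortho-substituted arene and a carbonyl group, needed as one enantiomer and then carried on under near-neutral conditions. The key step uses the fact that C3 is bonded to ring B and to the C4 aroyl carbon, which is the substitution pattern of the carbene carbon of a 2-aryl-2-diazo-1-arylethanone. Its two remaining bonds, C3–O and C3–C2, are made together from an alcohol and formaldehyde, while an ortho fluorine on ring A, inert towards the carbene, is kept as the leaving group for the later O1–C8a bond.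

## Logic of the disconnections

21 ⇒ 20. The three O–Si bonds are cut last. The phenols must be masked through base, a quinone oxidant and a carbene, and silyl ethers are the only masks that come off without acid, strong base or hydrogen. The forward step must use buffered fluoride and touch no skeletal bond.

20 ⇒ 19. The O3–CH2Ar bond is cut. The tertiary oxygen has to be capped while ring C closes, otherwise the tertiary alkoxide would attack C8a and give a five-membered ring. The cap is the very substituent that the key step installs. The forward step needs an oxidative ether cleavage that spares the silylated catechol and the vinyl group.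

19 ⇒ 18. The O1–C8a bond is cut. It sits ortho to the C4 carbonyl, the natural site for addition–elimination on a fluoroarene. The gain is an open-chain aldol with no ring C. The demand is that the primary alkoxide substitutes faster than it fragments by retro-aldol or takes over a silyl group.

18 ⇒ 14 + 15 + 16. The C3–O and C2–C3 bonds are cut together. Both end at C3, which then has only an aryl and an aroyl neighbour and maps onto a carbene carbon. The stereocentre, its oxygen and one carbon are removed at once, leaving three simple components. The forward step must trap the ylide at carbon before the proton shift, and on one face.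

14 ⇒ 13. The C=N2 bond is cut to the active methylene compound. The demand is a diazo transfer mild enough for aryl silyl ethers and free of hazardous diazoalkanes.

13 ⇒ 10 + 12. The C1'–Cα bond is cut, which divides the molecule into its two aromatic halves and makes the route convergent. The forward step must couple a hindered, electron-rich bromide to a ketone enolate once only, without a base that strips silyl ethers.

12 ⇒ 11 and 10 ⇒ 9 ⇒ 8. Only O–Si bonds and then the ketal C–O bonds are changed. The ketal that distinguishes the three adjacent oxygens cannot be removed from the target without acid, so the exchange for silyl ethers is placed on a robust, simple arene.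

8 ⇒ 7 ⇒ 6. The C1'–Br bond and then the O4'–CH3 bond are cut. Bromine is introduced after the allyl group is in place, when only one unhindered ring position is left; methylation of the single free phenol needs no selectivity.

6 ⇒ 4 ⇒ 2 + 3, and 2 ⇒ 1. The C5'–C bond is cut as a [3,3] shift from oxygen, which explains the inverted allyl unit and its position next to O4'. The O–allyl bond and the ketal follow. The ketal lets exactly one terminal hydroxyl of 1 react, which a direct alkylation of 1 could not guarantee.

## Other disconnections considered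

Alternative 1: The C3–C4 bond is cut. In the forward direction a chiral triazolium-derived carbene converts the aldehyde of the keto aldehyde A1 into an acyl anion equivalent, which adds to the tethered ring B ketone; this closes ring C and gives the tris-silyl ether A2.
- In its favour: ring closure and stereocentre come in one step, the tertiary hydroxyl is free from the start, no diazo compound is needed, and the enantioselective aldehyde–ketone benzoin closure to 3-hydroxychroman-4-ones is an established reaction type.
- Against it here: the electrophile is an electron-rich aryl ketone twisted by an ortho silyloxy group. Its α-aryloxy methylene is acidic, so the base that liberates the carbene can start an intramolecular aldol condensation onto the aldehyde and can attack aryl silyl ethers.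
- Comparison: A2 needs only desilylation, so this plan is about two steps shorter after its key step and is the better on step economy. On precedent for this ring system it is also the better. The chosen plan is the better on electrophile reactivity (formaldehyde is the smallest and most reactive partner, and the hindered ring B carbonyl is never attacked) and on working without base.

Alternative 2: The C3–O bond and the C4 carbonyl C–O bond are cut back to the furan double bond of the pterocarpene A3. In the forward direction a chiral Mn(salen)Cl complex with NaOCl epoxidises that bond, water opens the epoxide at the ketal carbon, and collapse of the hemiketal gives the ketone and frees the 2'-phenol in A4.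
- In its favour: the whole skeleton including ring C is assembled by classical chemistry before any stereochemistry, O2' is masked by the furan, and A4 is one desilylation from the target.
- Against it here: the double bond is tetrasubstituted and part of an aromatic benzofuran, a weak substrate class for oxo transfer from manganese, and face selection on a flat tetracycle is uncertain. Hypochlorite can chlorinate the electron-rich rings and oxidise the freed phenol.
- Comparison: in length the two plans are equal. In protecting-group economy and in the mildness of the endgame this alternative is the better, since it needs no base-mediated ring closure on an aldol. The chosen plan is preferred on the stereo-determining step, whose catalyst system is built for fully substituted carbinol centres, and on oxidant tolerance.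

Alternative 3: The epoxide-derived C3–O bond and the O1–C2 bond are cut. In the forward direction the α-methylene ketone A5 is epoxidised by H2O2 under Sc(OTf)3 with a chiral N,N'-dioxide ligand to the epoxide A6. Methanolysis of the ring A acetates then frees the 2-phenoxide, which opens the epoxide at CH2 (6-exo-tet) to give A7.
- In its favour: one flask sets C3 and closes ring C, the closure is gentle (a phenoxide on a primary epoxide carbon, with no aryl fluoride displacement), and neither a diazo compound nor a benzyl-type ether is needed.
- Against it here: A5 is a very reactive acceptor that can dimerise, polymerise or add methanol. Early loss of the ortho acetate would let the phenoxide add in conjugate fashion, which closes ring C without the C3 oxygen and without stereocontrol. The bulky ortho-substituted ring B at the α-carbon lies outside the usual range of the chelation-controlled epoxidation, and alkaline peroxide meets a para-acyl phenol and silyl ethers.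
- Comparison: this alternative is the better on step economy and on the mildness of ring closure. The chosen plan is preferred because its reactive intermediate is generated slowly under dilution and trapped at once, whereas A5 has to exist as a discrete, self-reactive compound. Both stereo-determining steps are extensions of known catalysis, so on that point the plans are equal.

Key step: step 11

Remarks on the chemistry:
- C3 is R in 18, 19, 20 and 21, because the ranking O > C4 > C2 > C1' holds in all four.
- The sense of induction of the phosphoric acid in step 11 cannot be predicted with certainty; the enantiomer that favours the 2R product is identified by a test reaction.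
- Compound 2 is also a catalogue compound; if bought, step 1 falls away.

## Steps

Step 1
Reactants: 1 pyrogallol
Product: 2 2,2-dimethyl-1,3-benzodioxol-4-ol
Conditions: Me2C(OMe)2, TsOH·H2O (cat.), PhMe, reflux, MeOH distilled off
Reagents that add atoms: 2,2-dimethoxypropane, COC(C)(C)OC
Why: Acid-catalysed ketal exchange (acetonide formation); a five-membered ketal can engage only two adjacent oxygens, so exactly one terminal hydroxyl stays free and the three hydroxyls are differentiated.

Step 2
Reactants: 2 2,2-dimethyl-1,3-benzodioxol-4-ol; 3 prenyl bromide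
Product: 4 2,2-dimethyl-4-(3-methylbut-2-enyloxy)-1,3-benzodioxole
Conditions: K2CO3, acetone, reflux
Reagents that add atoms: none
Why: Williamson etherification of the single free phenol with a primary allylic bromide; carbonate in acetone favours O- over C-alkylation.

Step 3
Reactants: 4 2,2-dimethyl-4-(3-methylbut-2-enyloxy)-1,3-benzodioxole
Product: 6 2,2-dimethyl-5-(2-methylbut-3-en-2-yl)-1,3-benzodioxol-4-ol, via dienone 5 (not isolated)
Conditions: PhNEt2, 185 °C, sealed tube, Ar
Reagents that add atoms: none
Why: Aromatic Claisen rearrangement; the [3,3] shift delivers the allyl unit inverted, as the 1,1-dimethylallyl group, to the only free ortho carbon (C5), and dienone 5 enolises to the phenol. The basic amine solvent suppresses acid-catalysed addition of the new phenol to its own vinyl group.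

Step 4
Reactants: 6 2,2-dimethyl-5-(2-methylbut-3-en-2-yl)-1,3-benzodioxol-4-ol
Product: 7 4-methoxy-2,2-dimethyl-5-(2-methylbut-3-en-2-yl)-1,3-benzodioxole
Conditions: MeI, K2CO3, DMF, 40 °C
Reagents that add atoms: iodomethane, CI
Why: Williamson O-methylation; the hindered phenoxide is the only acidic site and iodomethane is small enough to reach it in a dipolar solvent.

Step 5
Reactants: 7 4-methoxy-2,2-dimethyl-5-(2-methylbut-3-en-2-yl)-1,3-benzodioxole
Product: 8 7-bromo-4-methoxy-2,2-dimethyl-5-(2-methylbut-3-en-2-yl)-1,3-benzodioxole
Conditions: NBS (1.05 equiv), MeCN, 0 °C, dark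
Reagents that add atoms: N-bromosuccinimide, O=C1CCC(=O)N1Br
Why: Electrophilic aromatic bromination; C7 is para to the methoxy group and ortho to a ring oxygen, whereas C6 is shielded by the adjacent quaternary carbon, so substitution should go to C7. The neopentyl-type vinyl group is far less nucleophilic towards NBS than the trioxygenated arene.

Step 6
Reactants: 8 7-bromo-4-methoxy-2,2-dimethyl-5-(2-methylbut-3-en-2-yl)-1,3-benzodioxole
Product: 9 3-bromo-6-methoxy-5-(2-methylbut-3-en-2-yl)benzene-1,2-diol
Conditions: 2 M aq. HCl, MeOH, 60 °C, Ar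
Reagents that add atoms: none
Why: Acid-catalysed hydrolysis (transketalisation) of the aryl acetonide; dilute protic acid does not protonate the monosubstituted alkene and leaves the bromide and the methyl ether alone.

Step 7
Reactants: 9 3-bromo-6-methoxy-5-(2-methylbut-3-en-2-yl)benzene-1,2-diol
Product: 10 1-bromo-2,3-bis(tert-butyldimethylsilyloxy)-4-methoxy-5-(2-methylbut-3-en-2-yl)benzene
Conditions: TBSCl (3 equiv), imidazole, DMF, 40 °C
Reagents that add atoms: tert-butyldimethylsilyl chloride, CC(C)(C)[Si](C)(C)Cl
Why: Imidazole-promoted silylation of both phenols; silyl ethers are the only catechol masks that can be removed from the target without acid, base or hydrogen.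

Step 8
Reactants: 11 2'-fluoro-4'-hydroxyacetophenone
Product: 12 2'-fluoro-4'-(triisopropylsilyloxy)acetophenone
Conditions: TIPSCl, imidazole, DMF, 20 °C
Reagents that add atoms: triisopropylsilyl chloride, CC(C)[Si](Cl)(C(C)C)C(C)C
Why: Silylation of the phenol; an aryl silyl ether para to a ketone is the most base-labile of the three, so the bulkier triisopropylsilyl group is chosen to pass steps 9, 10 and 12.

Step 9
Reactants: 10 1-bromo-2,3-bis(tert-butyldimethylsilyloxy)-4-methoxy-5-(2-methylbut-3-en-2-yl)benzene; 12 2'-fluoro-4'-(triisopropylsilyloxy)acetophenone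
Product: 13 2-[2,3-bis(tert-butyldimethylsilyloxy)-4-methoxy-5-(2-methylbut-3-en-2-yl)phenyl]-1-[2-fluoro-4-(triisopropylsilyloxy)phenyl]ethanone
Conditions: Pd(OAc)2 (3 mol%), XPhos (6 mol%), K3PO4, PhMe, 90 °C
Reagents that add atoms: none
Why: Palladium-catalysed α-arylation of a ketone enolate; the bulky biaryl phosphine permits oxidative addition of the hindered electron-rich bromide, and the ortho substituent together with the greater acidity of the product (held as its enolate) should stop the reaction at monoarylation. K3PO4 in place of an alkoxide spares the aryl silyl ethers, and the C–F bond is inert to zerovalent palladium.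

Step 10
Reactants: 13 2-[2,3-bis(tert-butyldimethylsilyloxy)-4-methoxy-5-(2-methylbut-3-en-2-yl)phenyl]-1-[2-fluoro-4-(triisopropylsilyloxy)phenyl]ethanone
Product: 14 2-[2,3-bis(tert-butyldimethylsilyloxy)-4-methoxy-5-(2-methylbut-3-en-2-yl)phenyl]-2-diazo-1-[2-fluoro-4-(triisopropylsilyloxy)phenyl]ethanone
Conditions: p-ABSA (1.3 equiv), DBU (1.5 equiv), dry MeCN, 0 → 20 °C
Reagents that add atoms: 4-acetamidobenzenesulfonyl azide, CC(=O)Nc1ccc(cc1)S(=O)(=O)N=[N+]=[N-]
Why: Regitz diazo transfer; DBU deprotonates the doubly activated benzylic methylene and the enolate attacks the sulfonyl azide. The azide chosen has low shock sensitivity and no diazomethane is involved.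

Step 11
Reactants: 14 2-[2,3-bis(tert-butyldimethylsilyloxy)-4-methoxy-5-(2-methylbut-3-en-2-yl)phenyl]-2-diazo-1-[2-fluoro-4-(triisopropylsilyloxy)phenyl]ethanone; 15 4-methoxybenzyl alcohol; 16 formaldehyde
Product: 18 (2R)-2-[2,3-bis(tert-butyldimethylsilyloxy)-4-methoxy-5-(2-methylbut-3-en-2-yl)phenyl]-1-[2-fluoro-4-(triisopropylsilyloxy)phenyl]-3-hydroxy-2-(4-methoxybenzyloxy)propan-1-one, via oxonium ylide 17 (not isolated)
Conditions: Rh2(OAc)4 (2 mol%), TRIP [3,3'-bis(2,4,6-triisopropylphenyl)-1,1'-binaphthyl-2,2'-diyl hydrogen phosphate] (10 mol%; enantiomer chosen for the 2R aldol), 4 Å MS, CH2Cl2, −20 °C; 15 (3 equiv), 16 (1.5 equiv, dry THF solution); 14 added over 2 h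
Reagents that add atoms: none
Why: Proposed new method: Rh2(OAc)4 expels N2 from 14 to give a donor–acceptor rhodium carbene at C3, the hydroxyl of 15 adds to it, and the oxonium ylide 17 (an enol equivalent held planar by an O–H···O=C hydrogen bond) is intercepted at carbon by acid-activated formaldehyde before the 1,2-proton shift can give plain O–H insertion, so that C3–O and C2–C3 form in one operation; the closest known reaction type is the dirhodium and chiral phosphoric acid co-catalysed three-component trapping of alcohol-derived oxonium ylides of aryl diazoacetates and α-diazoketones by aldehydes, imines and formaldimine equivalents, which has not been shown for a diaryl diazoketone with free formaldehyde. No ring is closed. The new stereocentre C3 is controlled by the catalyst alone: the phosphoryl oxygen binds the ylide O–H and the acidic O–H binds formaldehyde, so the electrophile is delivered to one face of the enol. Formaldehyde has no prochiral face, so the whole induction rests on this face selection. Chemoselectivity for the alcohol over other carbene acceptors is required and is secured by the substrate: the ortho fluorine is not nucleophilic, O2' could reach the carbene only through a four-membered ring, and the vinyl group is neopentylic and meta to the carbene site. The alcohol is used in excess over formaldehyde so that free 15 and not its hemiformal is the main hydroxyl donor, and slow addition of 14 keeps the carbene concentration low and suppresses azine and dimer formation.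

Step 12
Reactants: 18 (2R)-2-[2,3-bis(tert-butyldimethylsilyloxy)-4-methoxy-5-(2-methylbut-3-en-2-yl)phenyl]-1-[2-fluoro-4-(triisopropylsilyloxy)phenyl]-3-hydroxy-2-(4-methoxybenzyloxy)propan-1-one
Product: 19 (3R)-3-[2,3-bis(tert-butyldimethylsilyloxy)-4-methoxy-5-(2-methylbut-3-en-2-yl)phenyl]-3-(4-methoxybenzyloxy)-7-(triisopropylsilyloxy)chroman-4-one
Conditions: NaH (1.2 equiv), THF (0.02 M), 0 °C
Reagents that add atoms: none
Why: Intramolecular nucleophilic aromatic substitution (addition–elimination); the primary alkoxide attacks the fluorine-bearing carbon activated by the ortho carbonyl and closes the six-membered ring, while the capped tertiary oxygen cannot compete. C3 has no hydrogen, so neither epimerisation nor β-elimination is possible; low temperature, dilution and the absence of DMF are chosen to favour ring closure over loss of formaldehyde and silyl transfer.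

Step 13
Reactants: 19 (3R)-3-[2,3-bis(tert-butyldimethylsilyloxy)-4-methoxy-5-(2-methylbut-3-en-2-yl)phenyl]-3-(4-methoxybenzyloxy)-7-(triisopropylsilyloxy)chroman-4-one
Product: 20 (3R)-3-[2,3-bis(tert-butyldimethylsilyloxy)-4-methoxy-5-(2-methylbut-3-en-2-yl)phenyl]-3-hydroxy-7-(triisopropylsilyloxy)chroman-4-one
Conditions: DDQ (1.5 equiv), CH2Cl2/pH 7 phosphate buffer (10:1), 0 → 20 °C
Reagents that add atoms: none
Why: Oxidative cleavage of the 4-methoxybenzyl ether by DDQ (hydride abstraction, then hydrolysis of the oxocarbenium ion); the catechol is still silylated and so is not oxidised, and ring B has no benzylic hydrogen. The buffer keeps acid away from the ionisable C3–O bond.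

Step 14
Reactants: 20 (3R)-3-[2,3-bis(tert-butyldimethylsilyloxy)-4-methoxy-5-(2-methylbut-3-en-2-yl)phenyl]-3-hydroxy-7-(triisopropylsilyloxy)chroman-4-one
Product: 21 (3R)-3-[2,3-dihydroxy-4-methoxy-5-(2-methylbut-3-en-2-yl)phenyl]-3,7-dihydroxychroman-4-one
Conditions: TBAF (3.5 equiv), AcOH (3.5 equiv), THF, 0 °C, Ar
Reagents that add atoms: none
Why: Fluoride-induced cleavage of the three aryl silyl ethers; acetic acid buffers the phenoxides so that the catechol is not exposed to base and air and the α-ketol cannot rearrange. C3 is not touched.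

## Compound list

1 | pyrogallol (benzene-1,2,3-triol) | Oc1cccc(O)c1O | starting material
2 | 2,2-dimethyl-1,3-benzodioxol-4-ol | CC1(C)Oc2cccc(O)c2O1 | intermediate
3 | prenyl bromide (1-bromo-3-methylbut-2-ene) | CC(C)=CCBr | starting material
4 | 2,2-dimethyl-4-(3-methylbut-2-enyloxy)-1,3-benzodioxole | CC(C)=CCOc1cccc2OC(C)(C)Oc12 | intermediate
5 | 2,2-dimethyl-5-(2-methylbut-3-en-2-yl)-1,3-benzodioxol-4(5H)-one (Claisen dienone) | C=CC(C)(C)C1C=CC2=C(OC(C)(C)O2)C1=O | intermediate (not isolated)
6 | 2,2-dimethyl-5-(2-methylbut-3-en-2-yl)-1,3-benzodioxol-4-ol | C=CC(C)(C)c1ccc2OC(C)(C)Oc2c1O | intermediate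
7 | 4-methoxy-2,2-dimethyl-5-(2-methylbut-3-en-2-yl)-1,3-benzodioxole | C=CC(C)(C)c1ccc2OC(C)(C)Oc2c1OC | intermediate
8 | 7-bromo-4-methoxy-2,2-dimethyl-5-(2-methylbut-3-en-2-yl)-1,3-benzodioxole | C=CC(C)(C)c1cc(Br)c2OC(C)(C)Oc2c1OC | intermediate
9 | 3-bromo-6-methoxy-5-(2-methylbut-3-en-2-yl)benzene-1,2-diol | C=CC(C)(C)c1cc(Br)c(O)c(O)c1OC | intermediate
10 | 1-bromo-2,3-bis(tert-butyldimethylsilyloxy)-4-methoxy-5-(2-methylbut-3-en-2-yl)benzene | C=CC(C)(C)c1cc(Br)c(O[Si](C)(C)C(C)(C)C)c(O[Si](C)(C)C(C)(C)C)c1OC | intermediate
11 | 2'-fluoro-4'-hydroxyacetophenone | CC(=O)c1ccc(O)cc1F | starting material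
12 | 2'-fluoro-4'-(triisopropylsilyloxy)acetophenone | CC(=O)c1ccc(O[Si](C(C)C)(C(C)C)C(C)C)cc1F | intermediate
13 | 2-[2,3-bis(tert-butyldimethylsilyloxy)-4-methoxy-5-(2-methylbut-3-en-2-yl)phenyl]-1-[2-fluoro-4-(triisopropylsilyloxy)phenyl]ethanone | C=CC(C)(C)c1cc(CC(=O)c2ccc(O[Si](C(C)C)(C(C)C)C(C)C)cc2F)c(O[Si](C)(C)C(C)(C)C)c(O[Si](C)(C)C(C)(C)C)c1OC | intermediate
14 | 2-[2,3-bis(tert-butyldimethylsilyloxy)-4-methoxy-5-(2-methylbut-3-en-2-yl)phenyl]-2-diazo-1-[2-fluoro-4-(triisopropylsilyloxy)phenyl]ethanone | C=CC(C)(C)c1cc(C(=[N+]=[N-])C(=O)c2ccc(O[Si](C(C)C)(C(C)C)C(C)C)cc2F)c(O[Si](C)(C)C(C)(C)C)c(O[Si](C)(C)C(C)(C)C)c1OC | intermediate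
15 | 4-methoxybenzyl alcohol | COc1ccc(CO)cc1 | starting material
16 | formaldehyde | C=O | starting material
17 | oxonium ylide from the carbene of 14 and 15 | C=CC(C)(C)c1cc([C-]([OH+]Cc2ccc(OC)cc2)C(=O)c2ccc(O[Si](C(C)C)(C(C)C)C(C)C)cc2F)c(O[Si](C)(C)C(C)(C)C)c(O[Si](C)(C)C(C)(C)C)c1OC | intermediate (not isolated)
18 | (2R)-2-[2,3-bis(tert-butyldimethylsilyloxy)-4-methoxy-5-(2-methylbut-3-en-2-yl)phenyl]-1-[2-fluoro-4-(triisopropylsilyloxy)phenyl]-3-hydroxy-2-(4-methoxybenzyloxy)propan-1-one | C=CC(C)(C)c1cc([C@@](C(=O)c2ccc(O[Si](C(C)C)(C(C)C)C(C)C)cc2F)(OCc2ccc(OC)cc2)CO)c(O[Si](C)(C)C(C)(C)C)c(O[Si](C)(C)C(C)(C)C)c1OC | intermediate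
19 | (3R)-3-[2,3-bis(tert-butyldimethylsilyloxy)-4-methoxy-5-(2-methylbut-3-en-2-yl)phenyl]-3-(4-methoxybenzyloxy)-7-(triisopropylsilyloxy)chroman-4-one | C=CC(C)(C)c1cc([C@@]2(OCc3ccc(OC)cc3)COc3cc(O[Si](C(C)C)(C(C)C)C(C)C)ccc3C2=O)c(O[Si](C)(C)C(C)(C)C)c(O[Si](C)(C)C(C)(C)C)c1OC | intermediate
20 | (3R)-3-[2,3-bis(tert-butyldimethylsilyloxy)-4-methoxy-5-(2-methylbut-3-en-2-yl)phenyl]-3-hydroxy-7-(triisopropylsilyloxy)chroman-4-one | C=CC(C)(C)c1cc([C@@]2(O)COc3cc(O[Si](C(C)C)(C(C)C)C(C)C)ccc3C2=O)c(O[Si](C)(C)C(C)(C)C)c(O[Si](C)(C)C(C)(C)C)c1OC | intermediate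
21 | (3R)-3-[2,3-dihydroxy-4-methoxy-5-(2-methylbut-3-en-2-yl)phenyl]-3,7-dihydroxychroman-4-one | C=CC(C)(C)c1cc([C@@]2(O)COc3cc(O)ccc3C2=O)c(O)c(O)c1OC | target

## Step count and least certain steps

Total step count: 14. Longest linear sequence: 13 steps (steps 1–7 and 9–14, from 1 to 21); step 8 is a one-step side branch.

Step 11 (key step; bears the label "Proposed new method:").
- What may go wrong: the 1,2-proton shift may outrun the trap, which ends in plain O–H insertion. The carbene may add to the oxygen of formaldehyde instead of to the alcohol. The hemiformal of 15 may act as hydroxyl donor. Face selection may be poor, because the electrophile is the smallest possible and has no prochiral face to help the catalyst.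
- Fallback (sets out from 14, returns at 18): the two bonds are made one after the other by known reactions and the enantiomers are then separated. Rh2(OAc)4 and 15 in CH2Cl2 convert 14 by ordinary O–H insertion into the racemic α-(4-methoxybenzyloxy) ketone F1. Its lithium enolate (LiHMDS, THF, −78 °C) is hydroxymethylated with monomeric 16 and quenched cold with acetic acid to give the racemic aldol F2. Preparative chromatography on a chiral stationary phase delivers 18.

Step 12.
- What may go wrong: retro-aldol loss of formaldehyde from the alkoxide, which destroys the stereocentre; transfer of a silyl group from O2' or from ring A to the alkoxide, after which the primary oxygen can no longer close the ring.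
- Fallback (sets out from 10, returns at 19): the aryl–oxygen bond is formed at palladium instead of by addition–elimination, so that no free alkoxide is present. 2'-Chloro-4'-hydroxyacetophenone F3 is silylated (TIPSCl, imidazole, DMF) to its triisopropylsilyl ether F4. α-Arylation with 10 under a ligand that leaves aryl chlorides alone (Pd(OAc)2, Xantphos, K3PO4, toluene, 90 °C) gives the chloro deoxybenzoin F5. Diazo transfer as in step 10 gives the chloro diazoketone F6, and the conditions of step 11 give the chloro aldol F7. Pd(OAc)2, 2-(di-tert-butylphosphino)-1,1'-binaphthyl and Cs2CO3 in toluene at 70 °C then close ring C by intramolecular C–O coupling to 19.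

Step 9.
- What may go wrong: sluggish oxidative addition to the hindered, electron-rich bromide with competing hydrodebromination; base-induced desilylation of the para-acyl aryl silyl ether; a second arylation.
- Fallback (sets out from 10 and 12, returns at 14, replacing steps 9 and 10): the aryl–carbon bond is formed on the diazo compound under nearly neutral conditions. Copper-catalysed halogen exchange (CuI, NaI, trans-N,N'-dimethylcyclohexane-1,2-diamine, dioxane, 110 °C) turns 10 into the aryl iodide F8. Ketone 12 is trifluoroacetylated (LiHMDS, CF3CO2CH2CF3, THF, −78 °C) to the trifluoromethyl diketone F9, which on detrifluoroacetylative diazo transfer (4-acetamidobenzenesulfonyl azide, Et3N, H2O, MeCN) gives the terminal diazoketone F10. Palladium-catalysed coupling of F8 with the diazo C–H bond of F10 (Pd(PPh3)4, Ag2CO3, Et3N, toluene, 20 °C) gives 14.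

Step 3.
- What may go wrong: Cope migration of the dienone to the free para position, which would place a normal prenyl group at C7; addition of the new phenol to its vinyl group at high temperature; thermal loss of the prenyl group.
- Fallback (sets out from 2, returns at 8, replacing steps 2–5): the para position is blocked before the rearrangement by the bromine that the route needs in any case. NBS in MeCN at −20 °C brominates 2 para to the hydroxyl to give the bromophenol F11 (any ortho isomer is removed at this stage). Prenylation with 3 and K2CO3 in acetone gives the bromo prenyl ether F12. Its Claisen rearrangement (PhNEt2, 185 °C) can end only at C5 and gives the bromo allylphenol F13, and methylation (MeI, K2CO3, DMF) gives 8.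

## Further compounds

F1 | step 11 | rac-2-[2,3-bis(tert-butyldimethylsilyloxy)-4-methoxy-5-(2-methylbut-3-en-2-yl)phenyl]-1-[2-fluoro-4-(triisopropylsilyloxy)phenyl]-2-(4-methoxybenzyloxy)ethanone | C=CC(C)(C)c1cc(C(OCc2ccc(OC)cc2)C(=O)c2ccc(O[Si](C(C)C)(C(C)C)C(C)C)cc2F)c(O[Si](C)(C)C(C)(C)C)c(O[Si](C)(C)C(C)(C)C)c1OC
F2 | step 11 | rac-2-[2,3-bis(tert-butyldimethylsilyloxy)-4-methoxy-5-(2-methylbut-3-en-2-yl)phenyl]-1-[2-fluoro-4-(triisopropylsilyloxy)phenyl]-3-hydroxy-2-(4-methoxybenzyloxy)propan-1-one (racemate of 18) | C=CC(C)(C)c1cc(C(C(=O)c2ccc(O[Si](C(C)C)(C(C)C)C(C)C)cc2F)(OCc2ccc(OC)cc2)CO)c(O[Si](C)(C)C(C)(C)C)c(O[Si](C)(C)C(C)(C)C)c1OC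
F3 | step 12 | 2'-chloro-4'-hydroxyacetophenone | CC(=O)c1ccc(O)cc1Cl
F4 | step 12 | 2'-chloro-4'-(triisopropylsilyloxy)acetophenone | CC(=O)c1ccc(O[Si](C(C)C)(C(C)C)C(C)C)cc1Cl
F5 | step 12 | 2-[2,3-bis(tert-butyldimethylsilyloxy)-4-methoxy-5-(2-methylbut-3-en-2-yl)phenyl]-1-[2-chloro-4-(triisopropylsilyloxy)phenyl]ethanone | C=CC(C)(C)c1cc(CC(=O)c2ccc(O[Si](C(C)C)(C(C)C)C(C)C)cc2Cl)c(O[Si](C)(C)C(C)(C)C)c(O[Si](C)(C)C(C)(C)C)c1OC
F6 | step 12 | 2-[2,3-bis(tert-butyldimethylsilyloxy)-4-methoxy-5-(2-methylbut-3-en-2-yl)phenyl]-1-[2-chloro-4-(triisopropylsilyloxy)phenyl]-2-diazoethanone | C=CC(C)(C)c1cc(C(=[N+]=[N-])C(=O)c2ccc(O[Si](C(C)C)(C(C)C)C(C)C)cc2Cl)c(O[Si](C)(C)C(C)(C)C)c(O[Si](C)(C)C(C)(C)C)c1OC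
F7 | step 12 | (2R)-2-[2,3-bis(tert-butyldimethylsilyloxy)-4-methoxy-5-(2-methylbut-3-en-2-yl)phenyl]-1-[2-chloro-4-(triisopropylsilyloxy)phenyl]-3-hydroxy-2-(4-methoxybenzyloxy)propan-1-one | C=CC(C)(C)c1cc([C@@](C(=O)c2ccc(O[Si](C(C)C)(C(C)C)C(C)C)cc2Cl)(OCc2ccc(OC)cc2)CO)c(O[Si](C)(C)C(C)(C)C)c(O[Si](C)(C)C(C)(C)C)c1OC
F8 | step 9 | 2,3-bis(tert-butyldimethylsilyloxy)-1-iodo-4-methoxy-5-(2-methylbut-3-en-2-yl)benzene | C=CC(C)(C)c1cc(I)c(O[Si](C)(C)C(C)(C)C)c(O[Si](C)(C)C(C)(C)C)c1OC
F9 | step 9 | 4,4,4-trifluoro-1-[2-fluoro-4-(triisopropylsilyloxy)phenyl]butane-1,3-dione | O=C(CC(=O)C(F)(F)F)c1ccc(O[Si](C(C)C)(C(C)C)C(C)C)cc1F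
F10 | step 9 | 2-diazo-1-[2-fluoro-4-(triisopropylsilyloxy)phenyl]ethanone | [N-]=[N+]=CC(=O)c1ccc(O[Si](C(C)C)(C(C)C)C(C)C)cc1F
F11 | step 3 | 7-bromo-2,2-dimethyl-1,3-benzodioxol-4-ol | CC1(C)Oc2c(Br)ccc(O)c2O1
F12 | step 3 | 7-bromo-2,2-dimethyl-4-(3-methylbut-2-enyloxy)-1,3-benzodioxole | CC(C)=CCOc1ccc(Br)c2OC(C)(C)Oc12
F13 | step 3 | 7-bromo-2,2-dimethyl-5-(2-methylbut-3-en-2-yl)-1,3-benzodioxol-4-ol | C=CC(C)(C)c1cc(Br)c2OC(C)(C)Oc2c1O
A1 | alternative 1 | 4-(tert-butyldimethylsilyloxy)-2-{2-[2,3-bis(tert-butyldimethylsilyloxy)-4-methoxy-5-(2-methylbut-3-en-2-yl)phenyl]-2-oxoethoxy}benzaldehyde | C=CC(C)(C)c1cc(C(=O)COc2cc(O[Si](C)(C)C(C)(C)C)ccc2C=O)c(O[Si](C)(C)C(C)(C)C)c(O[Si](C)(C)C(C)(C)C)c1OC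
A2 | alternative 1 | (3R)-3-[2,3-bis(tert-butyldimethylsilyloxy)-4-methoxy-5-(2-methylbut-3-en-2-yl)phenyl]-7-(tert-butyldimethylsilyloxy)-3-hydroxychroman-4-one | C=CC(C)(C)c1cc([C@@]2(O)COc3cc(O[Si](C)(C)C(C)(C)C)ccc3C2=O)c(O[Si](C)(C)C(C)(C)C)c(O[Si](C)(C)C(C)(C)C)c1OC
A3 | alternative 2 | 3,10-bis(tert-butyldimethylsilyloxy)-9-methoxy-8-(2-methylbut-3-en-2-yl)-6H-benzofuro[3,2-c]chromene | C=CC(C)(C)c1cc2c3COc4cc(O[Si](C)(C)C(C)(C)C)ccc4-c3oc2c(O[Si](C)(C)C(C)(C)C)c1OC
A4 | alternative 2 | (3R)-7-(tert-butyldimethylsilyloxy)-3-[3-(tert-butyldimethylsilyloxy)-2-hydroxy-4-methoxy-5-(2-methylbut-3-en-2-yl)phenyl]-3-hydroxychroman-4-one | C=CC(C)(C)c1cc([C@@]2(O)COc3cc(O[Si](C)(C)C(C)(C)C)ccc3C2=O)c(O)c(O[Si](C)(C)C(C)(C)C)c1OC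
A5 | alternative 3 | 4-{2-[2,3-bis(tert-butyldimethylsilyloxy)-4-methoxy-5-(2-methylbut-3-en-2-yl)phenyl]acryloyl}-1,3-phenylene diacetate | C=CC(C)(C)c1cc(C(=C)C(=O)c2ccc(OC(C)=O)cc2OC(C)=O)c(O[Si](C)(C)C(C)(C)C)c(O[Si](C)(C)C(C)(C)C)c1OC
A6 | alternative 3 | 4-({(2R)-2-[2,3-bis(tert-butyldimethylsilyloxy)-4-methoxy-5-(2-methylbut-3-en-2-yl)phenyl]oxiran-2-yl}carbonyl)-1,3-phenylene diacetate | C=CC(C)(C)c1cc([C@@]2(CO2)C(=O)c3ccc(OC(C)=O)cc3OC(C)=O)c(O[Si](C)(C)C(C)(C)C)c(O[Si](C)(C)C(C)(C)C)c1OC
A7 | alternative 3 | (3R)-3-[2,3-bis(tert-butyldimethylsilyloxy)-4-methoxy-5-(2-methylbut-3-en-2-yl)phenyl]-3,7-dihydroxychroman-4-one | C=CC(C)(C)c1cc([C@@]2(O)COc3cc(O)ccc3C2=O)c(O[Si](C)(C)C(C)(C)C)c(O[Si](C)(C)C(C)(C)C)c1OC
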